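## Retrosynthetic overview

1. Target 24 ⇐ 23 (global O‑demethylation) ⇐ 22 (ring‑A chromene by prenal annulation on the only free phenol) ⇐ 20 (two prenyl groups by Negishi coupling at bromides placed para to the two phenols of 18).
2. The C4 stereocentre comes from asymmetric transfer hydrogenation of the 4‑aryl‑2H‑chromene 17 (an o‑hydroxystyrene) with a chiral phosphoric acid.
3. The pyran ring of the chroman (O1–C2–C3–C4–C4a–C8a) is not closed directly. It arises by acid‑triggered contraction of the eight‑membered acetone ketal ring of 16 (O1–C2–O–C5'–C6'–C4–C4a–C8a, a dibenzo[d,g][1,3]dioxocine); the ketal carbon becomes C2 with both methyl groups and the exocyclic methylene on C4 becomes C3.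
4. Enabling feature: O1 on C8a (ring B) and the phenol oxygen on C5' (ring A, next to the C4‑bearing C6') are both ortho to the diarylmethine carbon C4, so one acetone unit can bridge them.
5. Diaryl ketone 12 comes from two derivatives of one resorcinol 5 (aryllithium 10 + aldehyde 9). Ring order: eight‑membered ketal → chroman ring (by contraction) → chromene ring on ring A.

Key step: step 12

Remark: atoms are numbered as in the target — chroman part O1, C2–C4, C4a, C5–C8, C8a (ring B); chromene part O1', C2'–C4', C4a', C5'–C8', C8a' (ring A, C6' bonded to C4). The enantiomer of the chiral phosphoric acid that leads to the drawn configuration in step 13 is assigned by a test reaction; both catalyst enantiomers are equally available.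

## Route

Step 1
Reactants: 1 3,5-bis(benzyloxy)benzaldehyde; 2 (4-methoxybenzyl)triphenylphosphonium chloride
Product: 4 1,3-bis(benzyloxy)-5-[2-(4-methoxyphenyl)ethenyl]benzene (E/Z mixture), via phosphonium ylide 3 (not isolated)
Conditions: KOtBu, THF, 0 °C → rt
Reagents that add atoms: none
Why: Wittig olefination with a semistabilised benzylic ylide; the E/Z ratio is irrelevant because the alkene is saturated in step 2.

Step 2
Reactants: 4 1,3-bis(benzyloxy)-5-[2-(4-methoxyphenyl)ethenyl]benzene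
Product: 5 5-[2-(4-methoxyphenyl)ethyl]benzene-1,3-diol
Conditions: H2 (1 atm), 10% Pd/C, EtOAc–EtOH, rt
Reagents that add atoms: none
Why: Heterogeneous hydrogenation should saturate the stilbene and hydrogenolyse both benzyl ethers in one operation, while the aryl methyl ether is inert.

Step 3
Reactants: 5 5-[2-(4-methoxyphenyl)ethyl]benzene-1,3-diol
Product: 6 1,3-bis(methoxymethoxy)-5-[2-(4-methoxyphenyl)ethyl]benzene
Conditions: MOMCl, iPr2NEt, CH2Cl2, 0 °C → rt
Reagents that add atoms: chloromethyl methyl ether (COCCl)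
Why: O‑alkylation of both phenols (MOM protection) installs the 1,3‑bis(OMOM) pattern needed for directed ortho‑metalation in step 7.

Step 4
Reactants: 5 5-[2-(4-methoxyphenyl)ethyl]benzene-1,3-diol
Product: 7 2,4-dihydroxy-6-[2-(4-methoxyphenyl)ethyl]benzaldehyde
Conditions: POCl3, DMF, MeCN, 0 °C → rt; then H2O, 50 °C
Reagents that add atoms: N,N-dimethylformamide (CN(C)C=O); water (O)
Why: Vilsmeier–Haack formylation; the resorcinol ring is far more nucleophilic than the anisole ring and should react at the carbon ortho to one OH and para to the other.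

Step 5
Reactants: 7 2,4-dihydroxy-6-[2-(4-methoxyphenyl)ethyl]benzaldehyde
Product: 8 4-formyl-3-hydroxy-5-[2-(4-methoxyphenyl)ethyl]phenyl 4-methylbenzenesulfonate
Conditions: TsCl (1.05 equiv), K2CO3, acetone, rt
Reagents that add atoms: 4-methylbenzenesulfonyl chloride (Cc1ccc(cc1)S(Cl)(=O)=O)
Why: Selective O‑sulfonylation of the para hydroxyl, because the ortho hydroxyl is held in a hydrogen bond to the formyl group (standard behaviour of 2,4‑dihydroxybenzaldehydes).

Step 6
Reactants: 8 4-formyl-3-hydroxy-5-[2-(4-methoxyphenyl)ethyl]phenyl 4-methylbenzenesulfonate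
Product: 9 4-formyl-3-(methoxymethoxy)-5-[2-(4-methoxyphenyl)ethyl]phenyl 4-methylbenzenesulfonate
Conditions: MOMCl, iPr2NEt, CH2Cl2, 0 → 40 °C
Reagents that add atoms: chloromethyl methyl ether (COCCl)
Why: MOM protection of the chelated phenol removes the acidic proton so that the aldehyde can accept one equivalent of aryllithium.

Step 7
Reactants: 6 1,3-bis(methoxymethoxy)-5-[2-(4-methoxyphenyl)ethyl]benzene; 9 4-formyl-3-(methoxymethoxy)-5-[2-(4-methoxyphenyl)ethyl]phenyl 4-methylbenzenesulfonate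
Product: 11 4-[{2,6-bis(methoxymethoxy)-4-[2-(4-methoxyphenyl)ethyl]phenyl}(hydroxy)methyl]-3-(methoxymethoxy)-5-[2-(4-methoxyphenyl)ethyl]phenyl 4-methylbenzenesulfonate (racemic), via aryllithium 10 (not isolated)
Conditions: 6, n-BuLi, THF, 0 °C; then 9, −78 → 0 °C; H2O
Reagents that add atoms: none
Why: Directed ortho‑metalation between the two OMOM groups, then 1,2‑addition to the aldehyde, which at −78 °C should be much faster than attack on the aryl sulfonate; the carbinol centre is racemic and is removed in step 8.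

Step 8
Reactants: 11 diaryl carbinol from step 7
Product: 12 4-{2,6-bis(methoxymethoxy)-4-[2-(4-methoxyphenyl)ethyl]benzoyl}-3-(methoxymethoxy)-5-[2-(4-methoxyphenyl)ethyl]phenyl 4-methylbenzenesulfonate
Conditions: Dess–Martin periodinane, CH2Cl2, rt
Reagents that add atoms: none
Why: Dess–Martin oxidation of a benzhydrol to the benzophenone; no other oxidisable group is present.

Step 9
Reactants: 12 tris-MOM diaryl ketone
Product: 13 4-{2,6-dihydroxy-4-[2-(4-methoxyphenyl)ethyl]benzoyl}-3-hydroxy-5-[2-(4-methoxyphenyl)ethyl]phenyl 4-methylbenzenesulfonate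
Conditions: 3 M HCl, MeOH–THF, 50 °C
Reagents that add atoms: none
Why: Acidic methanolysis of the three MOM acetals; aryl sulfonate, aryl methyl ethers and the ketone are stable.

Step 10
Reactants: 13 trihydroxy diaryl ketone
Product: 14 1-hydroxy-3,11-bis[2-(4-methoxyphenyl)ethyl]-6,6-dimethyl-12-oxo-12H-dibenzo[d,g][1,3]dioxocin-9-yl 4-methylbenzenesulfonate
Conditions: 2-methoxypropene, PPTS (5 mol%), 4 Å MS, CH2Cl2, 0 °C → rt
Reagents that add atoms: 2-methoxypropene (COC(C)=C)
Why: Acid‑catalysed acetonide formation (transketalisation); only the eight‑membered ketal between the ring‑A oxygen on C5' and one of the two equivalent ring‑B oxygens is possible, since the two ring‑B hydroxyls are meta to each other.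

Step 11
Reactants: 14 eight-membered ketal ketone
Product: 16 1-hydroxy-3,11-bis[2-(4-methoxyphenyl)ethyl]-6,6-dimethyl-12-methylidene-12H-dibenzo[d,g][1,3]dioxocin-9-yl 4-methylbenzenesulfonate, via tertiary carbinol 15 (not isolated)
Conditions: MeMgBr (4 equiv), THF, 0 °C → rt; aqueous work-up; then PPTS (5 mol%), MgSO4, CH2Cl2, rt
Reagents that add atoms: methylmagnesium bromide (C[Mg]Br)
Why: Grignard addition to an o‑hydroxybenzophenone (the magnesium phenolate chelates and activates the hindered carbonyl), then E1 dehydration of the doubly benzylic tertiary carbinol under an acid too weak to open the diaryl ketal.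

Step 12
Reactants: 16 12-methylidene dibenzo[d,g][1,3]dioxocine ketal
Product: 17 3-hydroxy-4-{5-hydroxy-7-[2-(4-methoxyphenyl)ethyl]-2,2-dimethyl-2H-chromen-4-yl}-5-[2-(4-methoxyphenyl)ethyl]phenyl 4-methylbenzenesulfonate
Conditions: Tf2NH (5 mol%), 4 Å MS, CH2Cl2, −20 °C → rt
Reagents that add atoms: none
Why: Proposed new method: the strong acid ionises the ketal C2–O bond to ring A and leaves an aryloxy‑oxocarbenium ion on O1 of ring B; the terminal carbon of the 1,1‑diarylethylene (the future C3) attacks C2, and loss of a proton from C3 of the resulting doubly benzylic C4 cation gives the 2H‑chromene, so the eight‑membered ring O1–C2–O–C5'–C6'–C4–C4a–C8a contracts to the six‑membered ring O1–C2–C3–C4–C4a–C8a in an atom‑neutral isomerisation driven by exchange of a C–O for a C–C bond and by styrene conjugation. The closest known reaction types are the Petasis–Ferrier rearrangement (a cyclic acetal opens to an oxocarbenium ion that recloses on a tethered carbon nucleophile) and Prins cyclisations of oxocarbenium ions released from ketals onto 1,1‑disubstituted alkenes. The pyran ring closes in the 6‑endo‑trig mode (both alkene carbons and the C2–O1 unit end inside the ring). No stereocentre is created, and the C4 cation is neither reduced nor trapped because no hydride donor or external nucleophile is present. The selectivity needed is ionisation towards O1 and not towards the ring‑A oxygen: the tosyloxy group on C8a', meta to the ketal oxygen on C5', makes that oxygen the better leaving group and the poorer carbenium donor, and ring B, whose C4a is flanked by two oxygens, stabilises the developing C4 cation best when it is the ring being annulated. Molecular sieves keep water away so that the oxocarbenium ion is not hydrolysed to acetone.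

Step 13
Reactants: 17 4-aryl-2H-chromen-5-ol
Product: 18 3-hydroxy-4-{(4R)-5-hydroxy-7-[2-(4-methoxyphenyl)ethyl]-2,2-dimethyl-3,4-dihydro-2H-chromen-4-yl}-5-[2-(4-methoxyphenyl)ethyl]phenyl 4-methylbenzenesulfonate
Conditions: TRIP (10 mol%, enantiomer chosen for the required 4R configuration), Hantzsch ester (1.3 equiv), toluene, 40 °C
Reagents that add atoms: none
Why: Chiral‑phosphoric‑acid‑catalysed asymmetric transfer hydrogenation of an o‑hydroxystyrene (2‑(1‑arylalkenyl)phenol type): protonation at C3 gives an o‑quinone methide/benzylic cation hydrogen‑bonded to the chiral phosphate and the Hantzsch ester delivers hydride to one face of C4, so the catalyst sets the C4 stereocentre and no other π‑system is reducible.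

Step 14
Reactants: 18 (4R)-chroman bis-phenol
Product: 19 2-bromo-4-{(4R)-8-bromo-5-hydroxy-7-[2-(4-methoxyphenyl)ethyl]-2,2-dimethyl-3,4-dihydro-2H-chromen-4-yl}-5-hydroxy-3-[2-(4-methoxyphenyl)ethyl]phenyl 4-methylbenzenesulfonate
Conditions: NBS (2.05 equiv), MeCN, −30 → 0 °C
Reagents that add atoms: N-bromosuccinimide (O=C1CCC(=O)N1Br)
Why: Electrophilic aromatic bromination para to each free phenol (C8 of the chroman and C8' of ring A), the usual preference of NBS in MeCN, with the anisole rings far less reactive; the benzylic stereocentre is not touched under ionic conditions.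

Step 15
Reactants: 19 dibromo bis-phenol
Product: 20 2-bromo-4-{(4R)-8-bromo-5-methoxy-7-[2-(4-methoxyphenyl)ethyl]-2,2-dimethyl-3,4-dihydro-2H-chromen-4-yl}-5-methoxy-3-[2-(4-methoxyphenyl)ethyl]phenyl 4-methylbenzenesulfonate
Conditions: MeI, K2CO3, DMF, rt
Reagents that add atoms: iodomethane (CI)
Why: Williamson O‑methylation masks the two phenols so that later only the oxygen on C8a' can take part in chromene formation; the aryl tosylate is stable to carbonate at rt.

Step 16
Reactants: 20 dibromo bis(methyl ether)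
Product: 21 5-methoxy-4-{(4R)-5-methoxy-7-[2-(4-methoxyphenyl)ethyl]-2,2-dimethyl-8-(3-methylbut-2-en-1-yl)-3,4-dihydro-2H-chromen-4-yl}-3-[2-(4-methoxyphenyl)ethyl]-2-(3-methylbut-2-en-1-yl)phenyl 4-methylbenzenesulfonate
Conditions: prenylzinc bromide (3 equiv, THF solution), Pd(OAc)2 (4 mol%), CPhos (8 mol%), THF, rt
Reagents that add atoms: (3-methylbut-2-en-1-yl)zinc bromide (CC(C)=CC[Zn]Br)
Why: Negishi coupling of both aryl bromides; the Pd–CPhos system is linear‑selective for prenylzinc reagents and at rt should leave the aryl tosylate alone.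

Step 17
Reactants: 21 diprenyl aryl tosylate
Product: 22 5-methoxy-4-{(4R)-5-methoxy-7-[2-(4-methoxyphenyl)ethyl]-2,2-dimethyl-8-(3-methylbut-2-en-1-yl)-3,4-dihydro-2H-chromen-4-yl}-3-[2-(4-methoxyphenyl)ethyl]-2-(3-methylbut-2-en-1-yl)phenol
Conditions: KOH, MeOH–THF, 60 °C
Reagents that add atoms: none
Why: Basic cleavage of the aryl sulfonate at sulfur frees the single phenol on C8a'; prenyl groups and methyl ethers are base‑stable.

Step 18
Reactants: 22 mono-phenol
Product: 23 (4R)-5-methoxy-4-{5-methoxy-7-[2-(4-methoxyphenyl)ethyl]-2,2-dimethyl-8-(3-methylbut-2-en-1-yl)-2H-chromen-6-yl}-7-[2-(4-methoxyphenyl)ethyl]-2,2-dimethyl-8-(3-methylbut-2-en-1-yl)-3,4-dihydro-2H-chromene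
Conditions: 3-methylbut-2-enal, ethylenediammonium diacetate (20 mol%), toluene, 110 °C
Reagents that add atoms: 3-methylbut-2-enal (CC(C)=CC=O)
Why: Amine‑salt‑catalysed condensation of the phenol with prenal at its only free ortho carbon (C4a'), then oxa‑6π electrocyclisation, gives the 2,2‑dimethyl‑2H‑chromene; closure can only occur on the C8a' oxygen because the C5' oxygen is methylated.

Step 19
Reactants: 23 tetramethyl ether
Product: 24 (4R)-4-{5-hydroxy-7-[2-(4-hydroxyphenyl)ethyl]-2,2-dimethyl-8-(3-methylbut-2-en-1-yl)-2H-chromen-6-yl}-7-[2-(4-hydroxyphenyl)ethyl]-2,2-dimethyl-8-(3-methylbut-2-en-1-yl)-3,4-dihydro-2H-chromen-5-ol (target)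
Conditions: NaSEt (excess), DMF, 140 °C; then aq. NH4Cl
Reagents that add atoms: none
Why: Thiolate SN2 O‑demethylation of the four aryl methyl ethers under basic, non‑electrophilic conditions that should spare the prenyl groups, the chromene and the benzylic stereocentre.

## Compound list

1 | 3,5-bis(benzyloxy)benzaldehyde | O=Cc1cc(OCc2ccccc2)cc(OCc2ccccc2)c1 | starting material
2 | (4-methoxybenzyl)triphenylphosphonium chloride | [Cl-].COc1ccc(C[P+](c2ccccc2)(c2ccccc2)c2ccccc2)cc1 | starting material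
3 | (4-methoxybenzylidene)triphenylphosphorane | COc1ccc(C=P(c2ccccc2)(c2ccccc2)c2ccccc2)cc1 | intermediate
4 | 1,3-bis(benzyloxy)-5-[2-(4-methoxyphenyl)ethenyl]benzene (E/Z mixture) | COc1ccc(C=Cc2cc(OCc3ccccc3)cc(OCc3ccccc3)c2)cc1 | intermediate
5 | 5-[2-(4-methoxyphenyl)ethyl]benzene-1,3-diol | COc1ccc(CCc2cc(O)cc(O)c2)cc1 | intermediate
6 | 1,3-bis(methoxymethoxy)-5-[2-(4-methoxyphenyl)ethyl]benzene | COCOc1cc(CCc2ccc(OC)cc2)cc(OCOC)c1 | intermediate
7 | 2,4-dihydroxy-6-[2-(4-methoxyphenyl)ethyl]benzaldehyde | COc1ccc(CCc2cc(O)cc(O)c2C=O)cc1 | intermediate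
8 | 4-formyl-3-hydroxy-5-[2-(4-methoxyphenyl)ethyl]phenyl 4-methylbenzenesulfonate | COc1ccc(CCc2cc(OS(=O)(=O)c3ccc(C)cc3)cc(O)c2C=O)cc1 | intermediate
9 | 4-formyl-3-(methoxymethoxy)-5-[2-(4-methoxyphenyl)ethyl]phenyl 4-methylbenzenesulfonate | COCOc1cc(OS(=O)(=O)c2ccc(C)cc2)cc(CCc2ccc(OC)cc2)c1C=O | intermediate
10 | {2,6-bis(methoxymethoxy)-4-[2-(4-methoxyphenyl)ethyl]phenyl}lithium | [Li]c1c(OCOC)cc(CCc2ccc(OC)cc2)cc1OCOC | intermediate
11 | 4-[{2,6-bis(methoxymethoxy)-4-[2-(4-methoxyphenyl)ethyl]phenyl}(hydroxy)methyl]-3-(methoxymethoxy)-5-[2-(4-methoxyphenyl)ethyl]phenyl 4-methylbenzenesulfonate (racemic) | COCOc1cc(CCc2ccc(OC)cc2)cc(OCOC)c1C(O)c1c(OCOC)cc(OS(=O)(=O)c2ccc(C)cc2)cc1CCc1ccc(OC)cc1 | intermediate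
12 | 4-{2,6-bis(methoxymethoxy)-4-[2-(4-methoxyphenyl)ethyl]benzoyl}-3-(methoxymethoxy)-5-[2-(4-methoxyphenyl)ethyl]phenyl 4-methylbenzenesulfonate | COCOc1cc(CCc2ccc(OC)cc2)cc(OCOC)c1C(=O)c1c(OCOC)cc(OS(=O)(=O)c2ccc(C)cc2)cc1CCc1ccc(OC)cc1 | intermediate
13 | 4-{2,6-dihydroxy-4-[2-(4-methoxyphenyl)ethyl]benzoyl}-3-hydroxy-5-[2-(4-methoxyphenyl)ethyl]phenyl 4-methylbenzenesulfonate | Oc1cc(CCc2ccc(OC)cc2)cc(O)c1C(=O)c1c(O)cc(OS(=O)(=O)c2ccc(C)cc2)cc1CCc1ccc(OC)cc1 | intermediate
14 | 1-hydroxy-3,11-bis[2-(4-methoxyphenyl)ethyl]-6,6-dimethyl-12-oxo-12H-dibenzo[d,g][1,3]dioxocin-9-yl 4-methylbenzenesulfonate | CC1(C)Oc2cc(CCc3ccc(OC)cc3)cc(O)c2C(=O)c2c(O1)cc(OS(=O)(=O)c3ccc(C)cc3)cc2CCc2ccc(OC)cc2 | intermediate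
15 | 1,12-dihydroxy-3,11-bis[2-(4-methoxyphenyl)ethyl]-6,6,12-trimethyl-12H-dibenzo[d,g][1,3]dioxocin-9-yl 4-methylbenzenesulfonate (racemic) | CC1(C)Oc2cc(CCc3ccc(OC)cc3)cc(O)c2C(C)(O)c2c(O1)cc(OS(=O)(=O)c3ccc(C)cc3)cc2CCc2ccc(OC)cc2 | intermediate
16 | 1-hydroxy-3,11-bis[2-(4-methoxyphenyl)ethyl]-6,6-dimethyl-12-methylidene-12H-dibenzo[d,g][1,3]dioxocin-9-yl 4-methylbenzenesulfonate | CC1(C)Oc2cc(CCc3ccc(OC)cc3)cc(O)c2C(=C)c2c(O1)cc(OS(=O)(=O)c3ccc(C)cc3)cc2CCc2ccc(OC)cc2 | intermediate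
17 | 3-hydroxy-4-{5-hydroxy-7-[2-(4-methoxyphenyl)ethyl]-2,2-dimethyl-2H-chromen-4-yl}-5-[2-(4-methoxyphenyl)ethyl]phenyl 4-methylbenzenesulfonate | CC1(C)C=C(c2c(O)cc(OS(=O)(=O)c3ccc(C)cc3)cc2CCc2ccc(OC)cc2)c2c(O)cc(CCc3ccc(OC)cc3)cc2O1 | intermediate
18 | 3-hydroxy-4-{(4R)-5-hydroxy-7-[2-(4-methoxyphenyl)ethyl]-2,2-dimethyl-3,4-dihydro-2H-chromen-4-yl}-5-[2-(4-methoxyphenyl)ethyl]phenyl 4-methylbenzenesulfonate | Cc1ccc(cc1)S(=O)(=O)Oc1cc(O)c([C@H]2CC(C)(C)Oc3cc(CCc4ccc(OC)cc4)cc(O)c32)c(CCc2ccc(OC)cc2)c1 | intermediate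
19 | 2-bromo-4-{(4R)-8-bromo-5-hydroxy-7-[2-(4-methoxyphenyl)ethyl]-2,2-dimethyl-3,4-dihydro-2H-chromen-4-yl}-5-hydroxy-3-[2-(4-methoxyphenyl)ethyl]phenyl 4-methylbenzenesulfonate | Cc1ccc(cc1)S(=O)(=O)Oc1cc(O)c([C@H]2CC(C)(C)Oc3c(Br)c(CCc4ccc(OC)cc4)cc(O)c32)c(CCc2ccc(OC)cc2)c1Br | intermediate
20 | 2-bromo-4-{(4R)-8-bromo-5-methoxy-7-[2-(4-methoxyphenyl)ethyl]-2,2-dimethyl-3,4-dihydro-2H-chromen-4-yl}-5-methoxy-3-[2-(4-methoxyphenyl)ethyl]phenyl 4-methylbenzenesulfonate | Cc1ccc(cc1)S(=O)(=O)Oc1cc(OC)c([C@H]2CC(C)(C)Oc3c(Br)c(CCc4ccc(OC)cc4)cc(OC)c32)c(CCc2ccc(OC)cc2)c1Br | intermediate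
21 | 5-methoxy-4-{(4R)-5-methoxy-7-[2-(4-methoxyphenyl)ethyl]-2,2-dimethyl-8-(3-methylbut-2-en-1-yl)-3,4-dihydro-2H-chromen-4-yl}-3-[2-(4-methoxyphenyl)ethyl]-2-(3-methylbut-2-en-1-yl)phenyl 4-methylbenzenesulfonate | Cc1ccc(cc1)S(=O)(=O)Oc1cc(OC)c([C@H]2CC(C)(C)Oc3c(CC=C(C)C)c(CCc4ccc(OC)cc4)cc(OC)c32)c(CCc2ccc(OC)cc2)c1CC=C(C)C | intermediate
22 | 5-methoxy-4-{(4R)-5-methoxy-7-[2-(4-methoxyphenyl)ethyl]-2,2-dimethyl-8-(3-methylbut-2-en-1-yl)-3,4-dihydro-2H-chromen-4-yl}-3-[2-(4-methoxyphenyl)ethyl]-2-(3-methylbut-2-en-1-yl)phenol | Oc1cc(OC)c([C@H]2CC(C)(C)Oc3c(CC=C(C)C)c(CCc4ccc(OC)cc4)cc(OC)c32)c(CCc2ccc(OC)cc2)c1CC=C(C)C | intermediate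
23 | (4R)-5-methoxy-4-{5-methoxy-7-[2-(4-methoxyphenyl)ethyl]-2,2-dimethyl-8-(3-methylbut-2-en-1-yl)-2H-chromen-6-yl}-7-[2-(4-methoxyphenyl)ethyl]-2,2-dimethyl-8-(3-methylbut-2-en-1-yl)-3,4-dihydro-2H-chromene | CC(C)=CCc1c(CCc2ccc(OC)cc2)c([C@H]2CC(C)(C)Oc3c(CC=C(C)C)c(CCc4ccc(OC)cc4)cc(OC)c32)c(OC)c2c1OC(C)(C)C=C2 | intermediate
24 | (4R)-4-{5-hydroxy-7-[2-(4-hydroxyphenyl)ethyl]-2,2-dimethyl-8-(3-methylbut-2-en-1-yl)-2H-chromen-6-yl}-7-[2-(4-hydroxyphenyl)ethyl]-2,2-dimethyl-8-(3-methylbut-2-en-1-yl)-3,4-dihydro-2H-chromen-5-ol | CC(C)=CCc1c(CCc2ccc(O)cc2)c([C@H]2CC(C)(C)Oc3c(CC=C(C)C)c(CCc4ccc(O)cc4)cc(O)c32)c(O)c2c1OC(C)(C)C=C2 | target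

## Step count and risks

Total step count: 19. Longest linear sequence: 18 steps (1, 2, 4–19).

Steps most likely to fail:

Step 12 (proposed new method). The ketal may ionise towards the ring‑A oxygen and close the pyran onto ring A, or the oxocarbenium ion may lose acetone by adventitious hydrolysis before the C–C bond forms. Fallback with known chemistry, closing the ring directly: from ketone 12, addition of 2‑methylprop‑1‑enylmagnesium bromide (THF, 0 °C) should give the tertiary allylic alcohol F1. Treatment with 2 M HCl in MeOH (40 °C) should remove the three MOM groups and ionise the alcohol; the dimethylallyl cation is captured at its CMe2 terminus by one of the two equivalent ring‑B phenols (the classical cyclodehydration route to 2,2‑dimethyl‑2H‑chromenes). This returns to the route at 17; any isomer closed on the ring‑A oxygen would be removed by chromatography.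

Step 13. Hydride transfer to the very congested diaryl cation, which has two ortho substituents on each aryl ring, may be slow or poorly face‑selective. Fallback: from 17, ionic hydrogenation (Et3SiH, TFA, CH2Cl2, 0 °C) should give the racemic chroman F2. Both phenols are acylated with (1R,2S,5R)‑menthyl chloroformate (pyridine, DMAP), the diastereomeric bis‑carbonates are separated by chromatography or crystallisation, and the (4R) bis‑carbonate F3 is cleaved with LiOH in aqueous THF at 0 °C to return 18.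

Step 14. Bromination may occur ortho instead of para to a phenol (C6 of the chroman, C4a' of ring A), or over‑bromination may set in. Fallback: from 18, both phenols are silylated (TIPSOTf, 2,6‑lutidine, CH2Cl2) to the bis‑TIPS ether F4, whose bulky silyloxy groups shield the flanking ortho positions. NBS in MeCN should then brominate para to each silyloxy group to give the dibromide F5, and TBAF (THF, 0 °C) removes the silyl groups to return 19.

## Further compounds

F1 | step 12 | 4-[1-{2,6-bis(methoxymethoxy)-4-[2-(4-methoxyphenyl)ethyl]phenyl}-1-hydroxy-3-methylbut-2-en-1-yl]-3-(methoxymethoxy)-5-[2-(4-methoxyphenyl)ethyl]phenyl 4-methylbenzenesulfonate (racemic) | COCOc1cc(CCc2ccc(OC)cc2)cc(OCOC)c1C(O)(C=C(C)C)c1c(OCOC)cc(OS(=O)(=O)c2ccc(C)cc2)cc1CCc1ccc(OC)cc1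
F2 | step 13 | racemic 3-hydroxy-4-{5-hydroxy-7-[2-(4-methoxyphenyl)ethyl]-2,2-dimethyl-3,4-dihydro-2H-chromen-4-yl}-5-[2-(4-methoxyphenyl)ethyl]phenyl 4-methylbenzenesulfonate | Cc1ccc(cc1)S(=O)(=O)Oc1cc(O)c(C2CC(C)(C)Oc3cc(CCc4ccc(OC)cc4)cc(O)c32)c(CCc2ccc(OC)cc2)c1
F3 | step 13 | bis[(1R,2S,5R)-menthyl carbonate] of 18 (both phenols acylated, 4R) | Cc1ccc(cc1)S(=O)(=O)Oc1cc(OC(=O)O[C@@H]2C[C@H](C)CC[C@H]2C(C)C)c([C@H]2CC(C)(C)Oc3cc(CCc4ccc(OC)cc4)cc(OC(=O)O[C@@H]4C[C@H](C)CC[C@H]4C(C)C)c32)c(CCc2ccc(OC)cc2)c1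
F4 | step 14 | bis(triisopropylsilyl) ether of 18 | Cc1ccc(cc1)S(=O)(=O)Oc1cc(O[Si](C(C)C)(C(C)C)C(C)C)c([C@H]2CC(C)(C)Oc3cc(CCc4ccc(OC)cc4)cc(O[Si](C(C)C)(C(C)C)C(C)C)c32)c(CCc2ccc(OC)cc2)c1
F5 | step 14 | bis(triisopropylsilyl) ether of 19 | Cc1ccc(cc1)S(=O)(=O)Oc1cc(O[Si](C(C)C)(C(C)C)C(C)C)c([C@H]2CC(C)(C)Oc3c(Br)c(CCc4ccc(OC)cc4)cc(O[Si](C(C)C)(C(C)C)C(C)C)c32)c(CCc2ccc(OC)cc2)c1Br
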